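Atoms carry the benzofuran numbering of the target throughout (O1, C2, C3, C3a, C4 to C7, C7a), also in open-chain intermediates.

## Analysis of the target

Target 24 is a 3,3a-dihydrobenzofuran-6(2H)-one: a tetrahydrofuran ring (O1, C2, C3, C3a, C7a) fused along C3a–C7a to a cross-conjugated cyclohexa-2,5-dienone (C3a, C4, C5, C6, C7, C7a). In the carbocycle, C7=C7a–O1 is a vinylogous ester and C4=C5(OMe) is the enol ether of an α-diketone. There are three contiguous stereocentres, C2 (S), C3 (S) and the all-carbon quaternary C3a (R): the aryl group on C2 is trans to the methyl group on C3, and the methyl group is cis to the allyl group on C3a, so C4 lies anti to the methyl group. Sensitive sites are the vinylogous ester (addition–elimination, acid hydrolysis), the benzylic C2–O1 bond (its oxygen is a vinylogous carboxylate and can leave), the 4-allyl-cyclohexadienone (allyl shifts on heating or in acid) and the terminal alkene. The difficulty is to build the quaternary C3a next to two stereocentres with the allyl group on the face of the methyl group, and to reach the dienone oxidation level without strong acid, strong base or heat at the end. The strategy rests on one relationship: C3a is α to C4, which becomes an aldehyde carbon when C4=C5 is opened as an aldol condensation, and C7a is the β-carbon of an enone whose β-oxygen is O1. Both C3a–C7a and C4=C5 can therefore come from one open-chain aldehyde carrying an alkoxy enone on O1, with the C7=C7a unsaturation added afterwards.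

## Retrosynthetic reasoning

**24 ⇒ 22 (through 23).** The C7=C7a double bond is removed first, because a Michael–aldol sequence can only deliver C7 as a methylene group. This traces the vinylogous ester of 24 to the β-alkoxy ketone 22. In the forward sense C7 is the only enolisable position of 22 (C5 is sp2, C3a is quaternary), so enol silane 23 forms with one regiochemistry and a palladium-mediated dehydrogenation can only take the C7a hydrogen. The C7a stereocentre is lost here, so it needs no control earlier.

**22 ⇒ 19.** The bonds C3a–C7a and C4=C5 are cut together. This removes both rings and the quaternary carbon at once and leaves chain 19, whose only fixed stereocentres are C2 and C3; the centre next to its formyl group is epimerisable and needs no control. Forward, a primary ammonium salt has to turn the α-branched aldehyde into its enamine, C3a has to add to C7a, and the methoxy ketone has to condense with C4.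

**19 ⇒ 18 ⇒ 17.** The formyl group is traced to a silyl-protected primary alcohol. A free C2 hydroxyl and a C4 aldehyde in one molecule would close to a five-membered lactol, so O1 must be vinylated while C4 is still a masked alcohol. A fluoride-labile silyl ether and a neutral periodinane oxidation are chosen because the alkoxy enone of 17 would not survive the aqueous acid needed to unmask an enol ether or an acetal.

**17 ⇒ 16 + 4.** The O1–C7a bond is cut. Forward, conjugate addition of the secondary hydroxyl of 16 to terminal ynone 4 gives the (E)-alkoxy enone with full atom economy. Ynone 4 carries C5, C6, C7, C7a and the methoxy group; it goes back to Weinreb amide 2 and Grignard reagent 3, and 2 to acid chloride 1.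

**16 ⇒ 15 ⇒ 14.** The two hydroxyls of 15 are primary and hindered secondary benzylic, so a bulky silyl chloride tells them apart. Diol 15 is the hydride-reduction product of lactone 14, in which O1 and C4 are tied into one ring and C4 is at the acid level.

**14 ⇒ 12 + 13.** The C3a–allyl bond is cut; alkylating a γ-lactone enolate with bromide 13 is the simplest way to place the allyl group next to C4. A path in which C3a would be a ketone carbon, receiving the allyl group from an organometallic reagent and C4 from a phosphorus ylide, was set aside. The β,γ-unsaturated ketone it needs has a doubly activated methylene and a β-oxygen, and a basic ylide would deprotonate, isomerise or eliminate it.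

**12 ⇒ 10 ⇒ 8.** The lactone carbonyl carbon (C4) is traced to the terminal alkene carbon of homoallylic alcohol 8 by anti-Markovnikov hydration to diol 10 and oxidative lactonisation. This changes no stereocentre.

**8 ⇒ 5 + 6.** The C2–C3 bond is cut. An anti-selective, catalyst-controlled crotylboration of aldehyde 5 with (E)-crotylboronate 6 sets C2 and C3 in one step, without an auxiliary to attach and remove.

## Alternatives that were turned down

**Alternative 1:** Disconnection at C3a–C4 and C7–C7a, a Robinson-type annulation of the vinyl ketone 3-methoxybut-3-en-2-one A1 onto lactone 14, whose carbonyl carbon is read here as C7a.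
- Forward key step: lactone 14 is deprotonated with KN(SiMe3)2 and its enolate adds through C3a to the methylene carbon of A1, which becomes C4. The methyl ketone is then enolised and its carbon, the future C7, acylates on the lactone carbonyl. An acidic work-up removes water and leaves the tetrahydrobenzofuranone A2, 3a-allyl-5-methoxy-3-methyl-2-(3,4,5-trimethoxyphenyl)-3,3a,4,5-tetrahydrobenzofuran-6(2H)-one. A C4–C5 dehydrogenation would finish.
- For: 14 is reached in four steps of the present route. The new bond at C3a forms on a rigid five-membered enolate anti to the neighbouring methyl group, which is the most dependable way to set this centre. The route would be about five steps shorter.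
- Against: a fully substituted enolate must add to A1, an α-alkoxy vinyl ketone that polymerises easily. The enolate left after the Michael step sits on the methoxy-bearing carbon and must move to the methyl group before the Claisen step, which then attacks a carbonyl flanked by the new quaternary carbon. Strong base is present throughout, and the C4=C5 bond must still be introduced next to the quaternary carbon.
- Comparison: on step count and on control of C3a this alternative is the stronger one, and it serves below as the fallback. The chosen strategy offers instead ring closure under buffered, nearly neutral conditions, the C4=C5 enol ether formed directly at the right oxidation level, and both rings closed in one catalytic operation.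

**Alternative 2:** Disconnection by [2+2] cycloaddition across the enol ether bond C3a=C7a.
- Forward key step: dichloroketene A3, generated in situ, is added to the enol ether (2S,3S)-3-methyl-4-(prop-2-enyl)-2-(3,4,5-trimethoxyphenyl)-2,3-dihydrofuran A4. The ketene carbonyl carbon (later C6) joins the nucleophilic C3a and the dichlorinated carbon (later C7) joins C7a, so that the four-membered ketone A5 forms with a cis ring fusion.
- For: ketene–enol ether cycloadditions are dependable and their regiochemistry follows from polarity. The concerted step tolerates the crowding at C3a, and approach anti to the C3 methyl would place the allyl group correctly.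
- Against: A5 holds only four of the six ring carbons. C4 and C5 must be inserted between C3a and C6 with the right migrating bond, the chlorine atoms removed, the methoxy group and C4=C5 installed and C7=C7a re-created, which is six or more steps after the key step. A4 is an acid-sensitive enol ether that has to be made first, and the allyl alkene is a second, slower ketenophile.
- Comparison: bond formation at C3a is more reliable than in the chosen cascade, but step economy is much poorer. The chosen route delivers all six ring carbons with their oxygen pattern in one step.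

**Alternative 3:** Disconnection at C3–CH3 and C3a–C4 on butenolide A6, (5S)-3-(prop-2-enyl)-5-(3,4,5-trimethoxyphenyl)furan-2(5H)-one.
- Forward key step: lithium dimethylcuprate A7 (Me2CuLi) adds its methyl group to C3 of A6 on the face away from the C2 aryl group. The enolate so formed is hydroxymethylated at C3a by formaldehyde A8 on the face away from the new methyl group, which gives hydroxymethyl lactone A9.
- For: conjugate addition with enolate trapping on a butenolide is robust. C3 and C3a are set in one pot by simple anti relationships, and the allyl group ends cis to methyl as required.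
- Against: C2 of A6 is a benzylic, γ-acidic position and can racemise under the basic conditions by γ-deprotonation to an achiral, furan-like dienolate. The cuprate must add to an α-substituted butenolide. A9 carries only C4 of the carbocycle, so C5, C6, C7 and the closure onto the lactone carbonyl remain, roughly five more steps ending in the same Claisen closure as Alternative 1.
- Comparison: stronger on C3/C3a control, weaker in convergence and length. The chosen route sets C2 and C3 by one catalytic crotylation and leaves the ring construction to a single step.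

Key step: step 12

## Route

Assumption: in step 3 the (S)-configured phosphoric acid is taken to direct crotyl transfer to the Si face of 5, by analogy with the Re-face preference of the (R)-acid in allylborations of aryl aldehydes.

Remark: the formyl-bearing carbon of 19 is configurationally labile and is drawn without configuration.

Step 1
Reactants: 1 methoxyacetyl chloride
Product: 2 N,2-dimethoxy-N-methylacetamide
Conditions: MeNH(OMe)·HCl, pyridine, CH2Cl2, 0 °C to rt
Reagents that add atoms: N,O-dimethylhydroxylamine hydrochloride, CNOC.Cl
Why: Acylation of the hydroxylamine by an acid chloride is fast and clean; the Weinreb amide is made so that the alkynyl Grignard reagent of step 2 adds only once.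

Step 2
Reactants: 2 N,2-dimethoxy-N-methylacetamide; 3 ethynylmagnesium bromide
Product: 4 1-methoxybut-3-yn-2-one
Conditions: THF, 0 °C; poured into cold aq. NaHSO4; used as a cold solution
Reagents that add atoms: none
Why: Weinreb ketone synthesis: the chelated tetrahedral adduct survives until the quench, so no tertiary alcohol forms. The inverse acidic quench protonates the released hydroxylamine before it can add to the ynone.

Step 3
Reactants: 5 3,4,5-trimethoxybenzaldehyde; 6 2-[(E)-but-2-enyl]-4,4,5,5-tetramethyl-1,3,2-dioxaborolane
Product: 8 (1S,2S)-2-methyl-1-(3,4,5-trimethoxyphenyl)but-3-en-1-ol, via borate ester 7 (not isolated)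
Conditions: (S)-3,3'-bis(2,4,6-triisopropylphenyl)-1,1'-binaphthyl-2,2'-diyl hydrogen phosphate (5 mol%), PhMe, −30 °C; aq. work-up
Reagents that add atoms: none
Why: Chiral phosphoric acid-catalysed crotylboration through a closed chair transition state: the (E)-geometry of 6 becomes the anti relationship of hydroxyl and methyl. The acid, bound to a boronate oxygen and the formyl hydrogen, exposes the Si face of 5, which gives the (1S,2S) isomer (future C2 and C3).

Step 4
Reactants: 8 (1S,2S)-2-methyl-1-(3,4,5-trimethoxyphenyl)but-3-en-1-ol
Product: 10 (1S,2S)-2-methyl-1-(3,4,5-trimethoxyphenyl)butane-1,4-diol, via organoborane 9 (not isolated)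
Conditions: 9-borabicyclo[3.3.1]nonane (2.5 equiv), THF, 0 °C to rt; then NaOH, H2O2, 0 °C
Reagents that add atoms: 9-borabicyclo[3.3.1]nonane, B1C2CCCC1CCC2 (boron stays in 9 only); hydrogen peroxide, OO
Why: Anti-Markovnikov hydroboration of the monosubstituted alkene with a bulky dialkylborane puts boron on the terminal carbon; oxidation with retention gives the primary alcohol. No stereocentre is touched.

Step 5
Reactants: 10 (1S,2S)-2-methyl-1-(3,4,5-trimethoxyphenyl)butane-1,4-diol
Product: 12 (4S,5S)-4-methyl-5-(3,4,5-trimethoxyphenyl)oxolan-2-one, via lactol 11 (not isolated)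
Conditions: (2,2,6,6-tetramethylpiperidin-1-yl)oxyl (20 mol%), PhI(OAc)2 (2.5 equiv), CH2Cl2, rt
Reagents that add atoms: none
Why: Oxoammonium oxidation is selective for the primary alcohol; the hydroxy aldehyde closes to lactol 11, which is oxidised on to the γ-lactone.

Step 6
Reactants: 12 (4S,5S)-4-methyl-5-(3,4,5-trimethoxyphenyl)oxolan-2-one; 13 allyl bromide
Product: 14 (3S,4S,5S)-4-methyl-3-(prop-2-enyl)-5-(3,4,5-trimethoxyphenyl)oxolan-2-one
Conditions: LiN(iPr)2, THF, −78 °C; then 13, −78 to −40 °C
Reagents that add atoms: none
Why: Alkylation of a γ-butyrolactone lithium enolate; the bromide enters anti to the adjacent methyl group, so the all-trans lactone is expected. This centre is erased later at the enamine stage in any case.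

Step 7
Reactants: 14 (3S,4S,5S)-4-methyl-3-(prop-2-enyl)-5-(3,4,5-trimethoxyphenyl)oxolan-2-one
Product: 15 (1S,2S,3S)-3-(hydroxymethyl)-2-methyl-1-(3,4,5-trimethoxyphenyl)hex-5-en-1-ol
Conditions: LiAlH4, THF, 0 °C
Reagents that add atoms: none
Why: Hydride reduction of the lactone to the 1,4-diol; the terminal alkene and the aryl ethers are inert.

Step 8
Reactants: 15 (1S,2S,3S)-3-(hydroxymethyl)-2-methyl-1-(3,4,5-trimethoxyphenyl)hex-5-en-1-ol
Product: 16 (1S,2S,3S)-3-{[tert-butyl(dimethyl)silyl]oxymethyl}-2-methyl-1-(3,4,5-trimethoxyphenyl)hex-5-en-1-ol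
Conditions: tBuMe2SiCl (1.05 equiv), imidazole, CH2Cl2, 0 °C
Reagents that add atoms: tert-butylchlorodimethylsilane, CC(C)(C)[Si](C)(C)Cl
Why: Silylation with the bulky chloride discriminates the primary hydroxyl from the hindered secondary benzylic one, which leaves O1 free.

Step 9
Reactants: 16 (1S,2S,3S)-3-{[tert-butyl(dimethyl)silyl]oxymethyl}-2-methyl-1-(3,4,5-trimethoxyphenyl)hex-5-en-1-ol; 4 1-methoxybut-3-yn-2-one
Product: 17 (E)-4-{[(1S,2S,3S)-3-{[tert-butyl(dimethyl)silyl]oxymethyl}-2-methyl-1-(3,4,5-trimethoxyphenyl)hex-5-enyl]oxy}-1-methoxybut-3-en-2-one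
Conditions: PMe3 (20 mol%), CH2Cl2, 0 °C to rt, slow addition of 4 (1.5 equiv)
Reagents that add atoms: none
Why: Phosphine-catalysed oxa-Michael addition of an alcohol to a terminal ynone: the phosphonium enolate deprotonates the alcohol, the alkoxide adds to the β-carbon and the phosphine is expelled. This gives the (E)-alkoxy enone without a base that could touch the silyl ether.

Step 10
Reactants: 17 (E)-4-{[(1S,2S,3S)-3-{[tert-butyl(dimethyl)silyl]oxymethyl}-2-methyl-1-(3,4,5-trimethoxyphenyl)hex-5-enyl]oxy}-1-methoxybut-3-en-2-one
Product: 18 (E)-4-{[(1S,2S,3S)-3-(hydroxymethyl)-2-methyl-1-(3,4,5-trimethoxyphenyl)hex-5-enyl]oxy}-1-methoxybut-3-en-2-one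
Conditions: HF·pyridine, pyridine, THF, 0 °C
Reagents that add atoms: none
Why: Fluoride cleavage of the primary silyl ether under buffered conditions that neither hydrolyse the alkoxy enone nor ionise the benzylic C–O bond.

Step 11
Reactants: 18 (E)-4-{[(1S,2S,3S)-3-(hydroxymethyl)-2-methyl-1-(3,4,5-trimethoxyphenyl)hex-5-enyl]oxy}-1-methoxybut-3-en-2-one
Product: 19 (3S,4S)-4-[(E)-4-methoxy-3-oxobut-1-enyloxy]-3-methyl-2-(prop-2-enyl)-4-(3,4,5-trimethoxyphenyl)butanal
Conditions: Dess–Martin periodinane, NaHCO3, CH2Cl2, 0 °C to rt
Reagents that add atoms: none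
Why: Dess–Martin oxidation of the primary alcohol under buffered neutral conditions; the aldehyde is used at once, and epimerisation at its α-carbon is of no consequence.

Step 12
Reactants: 19 (3S,4S)-4-[(E)-4-methoxy-3-oxobut-1-enyloxy]-3-methyl-2-(prop-2-enyl)-4-(3,4,5-trimethoxyphenyl)butanal
Product: 22 (2S,3S,3aR,7aS)-3a-allyl-5-methoxy-3-methyl-2-(3,4,5-trimethoxyphenyl)-3,3a,7,7a-tetrahydrobenzofuran-6(2H)-one, via keto aldehyde 20 (not isolated), via ketol 21 (not isolated)
Conditions: benzylammonium trifluoroacetate (30 mol%), CHCl3, 45 °C
Reagents that add atoms: none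
Why: Proposed new method: the ammonium salt condenses with the formyl group of 19 and the iminium tautomerises to the secondary enamine, which erases the labile centre and makes C3a nucleophilic; C3a then adds to C7a of the O1-tethered alkoxy enone and closes the tetrahydrofuran in a 5-exo-trig Michael step, giving 20 as its iminium. The ketone enolises toward the methoxy-bearing C5, the only α-carbon that can reach C4, and attacks the C4 iminium or aldehyde in a 6-(enolexo)-exo-trig aldol (Mannich) closure to 21, which eliminates by E1cB to the C4=C5 enone and returns the catalyst. The closest known reactions are enamine-mediated intramolecular Michael additions of α-branched aldehydes to enones and the Stork-type Robinson annulation of α,α-disubstituted aldehydes with vinyl ketones to 4,4-disubstituted cyclohexenones; neither has been run on a β-alkoxy enone tethered through its own oxygen. C2 and C3 are carried over unchanged from 19 and place aryl and methyl trans on the new ring. C3a is set in the Michael step: of the two rotamers about C3–C3a that can deliver C7a, the one with C3–H near the enamine plane on the side of C4 and the methyl group turned toward the allyl CH2 avoids allylic 1,3-strain with the amino-substituted terminus, and it puts C4 anti to the methyl group. C7a follows from the cis ring fusion that the aldol closure requires, can be corrected by reversible β-elimination and oxa-Michael re-addition of O1, and is removed in step 14. The step needs enamine formation to win over aza-Michael displacement of O1 from the alkoxy enone, which a catalytic amount of amine held as its trifluoroacetate salt is meant to secure, and it needs the facial selectivity at C3a just described.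

Step 13
Reactants: 22 (2S,3S,3aR,7aS)-3a-allyl-5-methoxy-3-methyl-2-(3,4,5-trimethoxyphenyl)-3,3a,7,7a-tetrahydrobenzofuran-6(2H)-one
Product: 23 (2S,3S,3aR,7aS)-3a-allyl-5-methoxy-3-methyl-6-(trimethylsilyloxy)-2-(3,4,5-trimethoxyphenyl)-2,3,3a,7a-tetrahydrobenzofuran
Conditions: LiN(SiMe3)2, Me3SiCl, Et3N, THF, −78 °C; non-aqueous work-up
Reagents that add atoms: chlorotrimethylsilane, C[Si](C)(C)Cl
Why: Kinetic enolisation with in-situ silylation: C7 is the only enolisable position of 22, and trapping at −78 °C is meant to outrun β-elimination of O1.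

Step 14
Reactants: 23 (2S,3S,3aR,7aS)-3a-allyl-5-methoxy-3-methyl-6-(trimethylsilyloxy)-2-(3,4,5-trimethoxyphenyl)-2,3,3a,7a-tetrahydrobenzofuran
Product: 24 (2S,3S,3aR)-3a-allyl-5-methoxy-3-methyl-2-(3,4,5-trimethoxyphenyl)-3,3a-dihydrobenzofuran-6(2H)-one
Conditions: Pd(OAc)2 (1.1 equiv), MeCN, rt
Reagents that add atoms: none
Why: Saegusa–Ito oxidation: the enol silane gives a palladium enolate at C7, and β-hydride elimination can only take the C7a hydrogen, which creates the C7=C7a bond of the vinylogous ester. C2, C3 and C3a are not involved.

## Compound list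

1 | methoxyacetyl chloride | COCC(=O)Cl | starting material
2 | N,2-dimethoxy-N-methylacetamide | COCC(=O)N(C)OC | intermediate
3 | ethynylmagnesium bromide | C#C[Mg]Br | starting material
4 | 1-methoxybut-3-yn-2-one | COCC(=O)C#C | intermediate
5 | 3,4,5-trimethoxybenzaldehyde | COc1cc(C=O)cc(OC)c1OC | starting material
6 | 2-[(E)-but-2-enyl]-4,4,5,5-tetramethyl-1,3,2-dioxaborolane | C/C=C/CB1OC(C)(C)C(C)(C)O1 | starting material
7 | 4,4,5,5-tetramethyl-2-{[(1S,2S)-2-methyl-1-(3,4,5-trimethoxyphenyl)but-3-enyl]oxy}-1,3,2-dioxaborolane | C=C[C@H](C)[C@H](OB1OC(C)(C)C(C)(C)O1)c1cc(OC)c(OC)c(OC)c1 | intermediate (not isolated)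
8 | (1S,2S)-2-methyl-1-(3,4,5-trimethoxyphenyl)but-3-en-1-ol | C=C[C@H](C)[C@H](O)c1cc(OC)c(OC)c(OC)c1 | intermediate
9 | 9-{(3S,4S)-4-[(9-borabicyclo[3.3.1]nonan-9-yl)oxy]-3-methyl-4-(3,4,5-trimethoxyphenyl)butyl}-9-borabicyclo[3.3.1]nonane | C1CCC2CCCC1B2CC[C@H](C)[C@H](OB1C2CCCC1CCC2)c1cc(OC)c(OC)c(OC)c1 | intermediate (not isolated)
10 | (1S,2S)-2-methyl-1-(3,4,5-trimethoxyphenyl)butane-1,4-diol | OCC[C@H](C)[C@H](O)c1cc(OC)c(OC)c(OC)c1 | intermediate
11 | (4S,5S)-4-methyl-5-(3,4,5-trimethoxyphenyl)oxolan-2-ol (both anomers) | OC1C[C@H](C)[C@@H](c2cc(OC)c(OC)c(OC)c2)O1 | intermediate (not isolated)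
12 | (4S,5S)-4-methyl-5-(3,4,5-trimethoxyphenyl)oxolan-2-one (aryl and methyl trans) | O=C1C[C@H](C)[C@@H](c2cc(OC)c(OC)c(OC)c2)O1 | intermediate
13 | allyl bromide (3-bromoprop-1-ene) | C=CCBr | starting material
14 | (3S,4S,5S)-4-methyl-3-(prop-2-enyl)-5-(3,4,5-trimethoxyphenyl)oxolan-2-one (all-trans) | O=C1[C@@H](CC=C)[C@H](C)[C@@H](c2cc(OC)c(OC)c(OC)c2)O1 | intermediate
15 | (1S,2S,3S)-3-(hydroxymethyl)-2-methyl-1-(3,4,5-trimethoxyphenyl)hex-5-en-1-ol | C=CC[C@H](CO)[C@H](C)[C@H](O)c1cc(OC)c(OC)c(OC)c1 | intermediate
16 | (1S,2S,3S)-3-{[tert-butyl(dimethyl)silyl]oxymethyl}-2-methyl-1-(3,4,5-trimethoxyphenyl)hex-5-en-1-ol | C=CC[C@H](CO[Si](C)(C)C(C)(C)C)[C@H](C)[C@H](O)c1cc(OC)c(OC)c(OC)c1 | intermediate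
17 | (E)-4-{[(1S,2S,3S)-3-{[tert-butyl(dimethyl)silyl]oxymethyl}-2-methyl-1-(3,4,5-trimethoxyphenyl)hex-5-enyl]oxy}-1-methoxybut-3-en-2-one | C=CC[C@H](CO[Si](C)(C)C(C)(C)C)[C@H](C)[C@H](O/C=C/C(=O)COC)c1cc(OC)c(OC)c(OC)c1 | intermediate
18 | (E)-4-{[(1S,2S,3S)-3-(hydroxymethyl)-2-methyl-1-(3,4,5-trimethoxyphenyl)hex-5-enyl]oxy}-1-methoxybut-3-en-2-one | C=CC[C@H](CO)[C@H](C)[C@H](O/C=C/C(=O)COC)c1cc(OC)c(OC)c(OC)c1 | intermediate
19 | (3S,4S)-4-[(E)-4-methoxy-3-oxobut-1-enyloxy]-3-methyl-2-(prop-2-enyl)-4-(3,4,5-trimethoxyphenyl)butanal (C2 labile, left open) | C=CCC(C=O)[C@H](C)[C@H](O/C=C/C(=O)COC)c1cc(OC)c(OC)c(OC)c1 | intermediate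
20 | (2S,3S,4S,5S)-2-(3-methoxy-2-oxopropyl)-4-methyl-3-(prop-2-enyl)-5-(3,4,5-trimethoxyphenyl)oxolane-3-carbaldehyde (formyl and oxopropyl cis; allyl cis to methyl) | C=CC[C@@]1(C=O)[C@H](CC(=O)COC)O[C@H](c2cc(OC)c(OC)c(OC)c2)[C@H]1C | intermediate (not isolated)
21 | (2S,3S,3aR,7aS)-3a-allyl-4-hydroxy-5-methoxy-3-methyl-2-(3,4,5-trimethoxyphenyl)hexahydrobenzofuran-6(2H)-one (C4 and C5 unassigned) | C=CC[C@@]12C(O)C(OC)C(=O)C[C@@H]1O[C@H](c1cc(OC)c(OC)c(OC)c1)[C@H]2C | intermediate (not isolated)
22 | (2S,3S,3aR,7aS)-3a-allyl-5-methoxy-3-methyl-2-(3,4,5-trimethoxyphenyl)-3,3a,7,7a-tetrahydrobenzofuran-6(2H)-one | C=CC[C@@]12C=C(OC)C(=O)C[C@@H]1O[C@H](c1cc(OC)c(OC)c(OC)c1)[C@H]2C | intermediate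
23 | (2S,3S,3aR,7aS)-3a-allyl-5-methoxy-3-methyl-6-(trimethylsilyloxy)-2-(3,4,5-trimethoxyphenyl)-2,3,3a,7a-tetrahydrobenzofuran | C=CC[C@@]12C=C(OC)C(O[Si](C)(C)C)=C[C@@H]1O[C@H](c1cc(OC)c(OC)c(OC)c1)[C@H]2C | intermediate
24 | (2S,3S,3aR)-3a-allyl-5-methoxy-3-methyl-2-(3,4,5-trimethoxyphenyl)-3,3a-dihydrobenzofuran-6(2H)-one | C=CC[C@@]12C=C(OC)C(=O)C=C1O[C@H](c1cc(OC)c(OC)c(OC)c1)[C@H]2C | target

## Step count and least certain steps

Total: 14 steps. Longest linear sequence: 12 steps (steps 3 to 14); steps 1 and 2 form a two-step branch that joins at step 9.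

**Step 12 (key step, the new method).**
- What may go wrong: facial discrimination at C3a may be insufficient, because the allylic-strain preference competes with the enamine geometry that has nitrogen on the allyl side. The free amine may displace O1 from the alkoxy enone by aza-Michael addition–elimination, which severs the tether. The sequence may stall after the Michael step if enolisation toward C5 is slow.
- Fallback (known chemistry): it sets out from lactone 14 and comes back to the route at 24, reading the lactone carbonyl as C7a and setting C3a by enolate alkylation on the ring. The potassium enolate of 14 (KN(SiMe3)2, THF, −78 °C) is added to A1. Attack anti to the ring methyl should give (3S,4S,5S)-3-(2-methoxy-3-oxobutyl)-4-methyl-3-(prop-2-enyl)-5-(3,4,5-trimethoxyphenyl)oxolan-2-one F1. LiN(SiMe3)2 then forms the methyl ketone enolate, which closes onto the lactone carbonyl in a Claisen condensation. p-Toluenesulfonic acid re-closes O1 onto C7a with dehydration to (2S,3S,3aS)-3a-allyl-5-methoxy-3-methyl-2-(3,4,5-trimethoxyphenyl)-3,3a,4,5-tetrahydrobenzofuran-6(2H)-one F2 (the same compound as A2). Deprotonation at C5 with LiN(iPr)2 and silylation gives (2S,3S,3aS)-3a-allyl-5-methoxy-3-methyl-6-(trimethylsilyloxy)-2-(3,4,5-trimethoxyphenyl)-2,3,3a,4-tetrahydrobenzofuran F3. Pd(OAc)2 then removes the C4 hydrogen and gives 24.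

**Step 9.**
- What may go wrong: phosphine-initiated oligomerisation of ynone 4 may outpace addition of the hindered secondary benzylic alcohol.
- Fallback: it sets out from 4 and 16 and comes back at 17 by acid-catalysed alkoxy exchange instead of conjugate addition. Ynone 4 is first converted with methanol and a trace of Et3N into the stable (E)-1,4-dimethoxybut-3-en-2-one F4. F4 in excess is then heated with 16 and pyridinium p-toluenesulfonate in toluene while methanol is removed, which gives 17.

**Step 13.**
- What may go wrong: β-elimination of O1 from the lithium enolate may open the tetrahydrofuran before silylation.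
- Fallback: it sets out from 22 and comes back at 24 without an enolate, by direct dehydrogenation with 2-iodoxybenzoic acid in DMSO at 65 °C. No new compound is made.

**Step 14.**
- What may go wrong: palladium may turn to the allyl group (alkene isomerisation, or insertion of the alkene into the palladium enolate) instead of β-hydride elimination.
- Fallback: it sets out from 23 and comes back at 24 without metal, by oxidation with 2,3-dichloro-5,6-dicyano-1,4-benzoquinone and 2,6-lutidine in CH2Cl2 at 0 °C (hydride abstraction from C7a assisted by O1). No new compound is made.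

## Further compounds

F1 | step 12 | (3S,4S,5S)-3-(2-methoxy-3-oxobutyl)-4-methyl-3-(prop-2-enyl)-5-(3,4,5-trimethoxyphenyl)oxolan-2-one (epimers at the methoxy-bearing carbon) | C=CC[C@@]1(CC(OC)C(C)=O)C(=O)O[C@H](c2cc(OC)c(OC)c(OC)c2)[C@H]1C
F2 | step 12 | (2S,3S,3aS)-3a-allyl-5-methoxy-3-methyl-2-(3,4,5-trimethoxyphenyl)-3,3a,4,5-tetrahydrobenzofuran-6(2H)-one (C5 epimers) | C=CC[C@@]12CC(OC)C(=O)C=C1O[C@H](c1cc(OC)c(OC)c(OC)c1)[C@H]2C
F3 | step 12 | (2S,3S,3aS)-3a-allyl-5-methoxy-3-methyl-6-(trimethylsilyloxy)-2-(3,4,5-trimethoxyphenyl)-2,3,3a,4-tetrahydrobenzofuran | C=CC[C@@]12CC(OC)=C(O[Si](C)(C)C)C=C1O[C@H](c1cc(OC)c(OC)c(OC)c1)[C@H]2C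
F4 | step 9 | (E)-1,4-dimethoxybut-3-en-2-one | COCC(=O)/C=C/OC
F0 | step 13 | none | none
F0 | step 14 | none | none
A1 | alternative 1 | 3-methoxybut-3-en-2-one | C=C(OC)C(C)=O
A2 | alternative 1 | (2S,3S,3aS)-3a-allyl-5-methoxy-3-methyl-2-(3,4,5-trimethoxyphenyl)-3,3a,4,5-tetrahydrobenzofuran-6(2H)-one (C5 epimers) | C=CC[C@@]12CC(OC)C(=O)C=C1O[C@H](c1cc(OC)c(OC)c(OC)c1)[C@H]2C
A3 | alternative 2 | dichloroketene | O=C=C(Cl)Cl
A4 | alternative 2 | (2S,3S)-3-methyl-4-(prop-2-enyl)-2-(3,4,5-trimethoxyphenyl)-2,3-dihydrofuran | C=CCC1=CO[C@H](c2cc(OC)c(OC)c(OC)c2)[C@H]1C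
A5 | alternative 2 | 5-allyl-7,7-dichloro-4-methyl-3-(3,4,5-trimethoxyphenyl)-2-oxabicyclo[3.2.0]heptan-6-one (cis-fused; allyl cis to methyl; aryl trans to methyl) | C=CC[C@@]12C(=O)C(Cl)(Cl)[C@@H]1O[C@H](c1cc(OC)c(OC)c(OC)c1)[C@H]2C
A6 | alternative 3 | (5S)-3-(prop-2-enyl)-5-(3,4,5-trimethoxyphenyl)furan-2(5H)-one | C=CCC1=C[C@@H](c2cc(OC)c(OC)c(OC)c2)OC1=O
A7 | alternative 3 | lithium dimethylcuprate, Me2CuLi | [Li+].C[Cu-]C
A8 | alternative 3 | formaldehyde | C=O
A9 | alternative 3 | (3R,4S,5S)-3-(hydroxymethyl)-4-methyl-3-(prop-2-enyl)-5-(3,4,5-trimethoxyphenyl)oxolan-2-one | C=CC[C@@]1(CO)C(=O)O[C@H](c2cc(OC)c(OC)c(OC)c2)[C@H]1C
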